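The readings are calculated with made-up constants; noise was put on by code.

Your flask holds 12 mM of starting material and 14.4 mM of coupling partner, and it is the amounts at the peak of target that you can reckon from the earlier runs.

| flask | starting material | coupling partner | remark | time |
|---|---|---|---|---|
| ash | 6 mM | 1.2 equiv | run made earlier |  |
| oak | 9 mM | 1.2 equiv | run made earlier |  |
| birch | 12 mM | 0.60 equiv | run made earlier |  |
| flask | 12 mM | 1.20 equiv |  | 15 d |

| run | time / d | target / % | starting material / % |
|---|---|---|---|
| ash | 0.250 | 14.0 | 80.7 |
| ash | 0.500 | 21.8 | 69.1 |
| ash | 1.04 | 29.0 | 53.7 |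
| ash | 2.00 | 27.5 | 38.2 |
| ash | 4.00 | 14.8 | 22.9 |
| ash | 10.0 | 2.2 | 8.8 |
| oak | 0.250 | 18.5 | 73.7 |
| oak | 0.500 | 29.5 | 62.0 |
| oak | 1.04 | 34.5 | 44.3 |
| oak | 2.00 | 28.9 | 28.7 |
| oak | 4.00 | 14.4 | 16.8 |
| oak | 10.0 | 1.2 | 4.7 |
| birch | 0.250 | 13.3 | 82.0 |
| birch | 0.625 | 22.1 | 70.6 |
| birch | 1.67 | 21.7 | 54.6 |
| birch | 4.00 | 9.0 | 45.6 |
| birch | 10.0 | 0.8 | 40.0 |

(scatter of a reading: 0.5 percentage points)
- when, up to 15 d, the flask holds most target
- the amount of target, in percent of the starting material charged, at that time
- earliest time at which at least nineteen twentieths of that best amount are there, in d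
- latest time at which they still are, in d


Let a and p be the fractions of charged starting material present as starting material and as target, c the starting concentration and E the equivalents. Birch stalls near 40.0% on 0.60 equiv, so I take coupling as one to one, and partner left is c(E − 1 + a). If making goes with starting material times partner and loss goes with target, then at the peak, where the two are equal, p/a divided by partner left is a constant. The highest target readings give 0.122 mM⁻¹ in ash and 0.135 mM⁻¹ in oak. I carry their mean, 0.128 mM⁻¹, as the peak ratio σ, an apparent second-order constant of making over a first-order constant of loss.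

Now turn the question round. For target to equal starting material at the peak, the symmetric case, partner left must be 7.79 mM. In this flask that means a = 44.9%, with 10.2% missing. But the peak readings miss 17.3% in ash and 21.2% in oak, and a straight line in concentration gives 25.1% for this flask. Solving the ratio and that balance together, my own reckoning gives p = 35.7% with partner left 7.10 mM, short of the symmetric case.

The forecast, “Stepping the flask by hand”, puts 37% at 1 d, with the window from 0.68 d to 1.5 d. The forecast's figure stands a little above mine, and the times are the forecast's, not mine.

The flask gives 38.5% at 0.932 d, with the window from 0.641 d to 1.32 d.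

    starting material + coupling partner ⇌ intermediate (K = 10.0 L mol⁻¹, k = 1.20 L mol⁻¹ min⁻¹)
    intermediate ⇌ target + by-product (K = 0.510 M, k = 0.00820 min⁻¹)
    target → over-reaction product A (k = 4.80 × 10⁻⁴ min⁻¹)
    target → over-reaction product B (k = 3.00 × 10⁻⁶ min⁻¹)

At that best time this flask has 40.4% starting material and 7.24 mM of partner, with target below starting material and partner left under 7.79 mM. Take a neighbour flask at 3.0 mM with the same equivalents. The line gives 13.4% missing, and σ then gives p = 21.4%. The best that neighbour flask reaches is 21.5%.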